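| flask | substrate | reagent | free catalyst | second catalyst | temperature | remark | time |
|---|---|---|---|---|---|---|---|
| elm | 0.10 M | 0.15 M | 5 mM | 13 mM | 55 °C | run made earlier |  |
| alder | 0.10 M | 0.15 M | 7 mM | 13 mM | 70 °C | run made earlier |  |
| birch | 0.10 M | 0.15 M | 11 mM | 13 mM | 55 °C | run made earlier |  |
| cedar | 0.20 M | 0.15 M | 5 mM | 13 mM | 70 °C | run made earlier |  |
| north-west | 0.10 M | 0.150 M | 5.0 mM | 13 mM | 70 °C | everything together at the start | 5.0 min |
| north | 0.10 M | 0.150 M | 5.0 mM | 13 mM |  | everything together at the start at 40 °C, warmed to 70 °C at 4.0 min | 5.0 min |
| west | 0.10 M | 0.150 M (fed, over 4.0 min) | 5.0 mM | 13 mM |  | the addition at 40 °C, then warmed to 70 °C; the feed brings no volume worth counting | 5.0 min |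
| south-west | 0.10 M | 0.150 M (fed, over 4.0 min) | 5.0 mM | 13 mM | 70 °C | all else is in the flask from the start; the feed brings no volume worth counting | 5.0 min |

- elm (time / min: side product / %, target / %): 0.833: 5, 0; 2.00: 16, 4; 4.00: 36, 6; 6.00: 50, 11
- alder (time / min: side product / %, target / %): 0.500: 10, 1; 1.00: 35, 4; 2.50: 76, 9; 6.00: 90, 11
- birch (time / min: side product / %, target / %): 3.00: 34, 9; 6.00: 56, 15; 10.0: 72, 16; 12.0: 73, 17
- cedar (time / min: side product / %, target / %): 1.50: 47, 6; 3.00: 75, 9; 5.00: 89, 9; 6.00: 91, 7

(scatter of a reading: 1.5 percentage points)

* the flask that comes out highest in amount of side product, in percent of the substrate charged, or "all alike" when all lie within 1.5 percentage points (north-west / north / west / south-west / all alike)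
* side product at the end, in percent of the substrate charged, north-west
* side product at the end, in percent of the substrate charged, north
* side product at the end, in percent of the substrate charged, west
* side product at the end, in percent of the substrate charged, south-west



Late in the alder run, the part of the charge seen neither as target nor as side product is read as falling exponentially. In alder its constant is 0.935 min⁻¹, which gives the clearance half-life, the time in which this unseen remainder halves at 70 °C: 0.741 min. At 55 °C, elm with 5 mM free catalyst reads 0.198 min⁻¹ and birch with 11 mM reads 0.225 min⁻¹, so free catalyst barely shows in this constant. Before clearance comes a lag, the induction period: extrapolated back, 0.693 min in cedar at 70 °C and 1.25 min in elm at 55 °C. A molecule clearing the remainder then meets a fork, where alder's last reading gives side product a chance of 89.1%.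

North can be reckoned from two extremes. If the cold hold had passed every molecule through the lag, the hot 1.00 min would give 54.1%. If the hold had done nothing, the lag would come out of that time and give 22.3%. Continuing the lags geometrically to 40 °C gives about 2.27 min, shorter than the hold, so about 17.2% stays behind the lag. My reckoning for north is therefore 48.6%, and I take west as about the same, since cedar's 0.182 M of side product exceeds its reagent charge of 0.15 M, so side product does not take up reagent one for one. North-west gives 87.5%. In south-west the reagent averages half its charge during the feed, so I take the target's chance as 5.45% and side product reaches 92.9%, the highest.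

The forecast names south-west and gives 86%, 43%, 46% and 89% in the order asked, saying that the hold “partly activates the catalyst”. My north stands above its figure.

The flasks give 88.9%, 51.2%, 52.1% and 93.6%, with south-west highest.

    substrate + free catalyst → free catalyst + intermediate (k = 4.10 M⁻¹ s⁻¹, Ea = 39.0 kJ mol⁻¹)
    reagent + second catalyst + intermediate → second catalyst + target (k = 0.840 M⁻² s⁻¹, Ea = 43.0 kJ mol⁻¹)
    intermediate → side product (k = 0.0160 s⁻¹, Ea = 99.0 kJ mol⁻¹)
    (constants at 70 °C)

In north, intermediate is made 7.15 times faster than it is used at 1.86 min, and that ratio is 0.277 at 5.00 min. At 4.00 min north holds 64.1% as intermediate, and the hot 1.00 min that follows lasts 1.35 clearance half-lives. For the neighbour of north charged with 8.50 mM free catalyst, taking the lag as inverse to free catalyst leaves 5.03% behind it, and the half-life then gives 52.5%. The computed flask gives 57.2%.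

The data come from a simulation for an exercise, noise included.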